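Readings and results were computed with made-up constants, noise included.

No constant is given, so I begin by reading one from the runs and turning it into a time. Reagent attacks substrate and then what is made from it, double product among them.

| flask | substrate | reagent | remark | time |
|---|---|---|---|---|
| Wednesday's | 27 mM | 16 mM | run made earlier |  |
| Friday's | 27 mM | 350 mM | run made earlier |  |
| noon | 27 mM | 25.0 mM |  | 2.0 h |
| dusk | 27 mM | 50.0 mM |  | 2.0 h |
| winter | 27 mM | 100 mM |  | 2.0 h |
| spring | 27 mM | 200 mM |  | 2.0 h |
| dawn | 27 mM | 400 mM |  | 2.0 h |

| run | time / min | double product / % | substrate / % |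
|---|---|---|---|
| Wednesday's | 6.00 | 4.0 | 83.4 |
| Wednesday's | 15.0 | 6.5 | 69.0 |
| Wednesday's | 30.0 | 10.2 | 65.0 |
| Wednesday's | 50.0 | 11.1 | 62.4 |
| Wednesday's | 60.0 | 11.2 | 61.8 |
| Wednesday's | 80.0 | 11.7 | 62.2 |
| Friday's | 6.00 | 4.1 | 1.4 |
| Friday's | 15.0 | 0 | 0.9 |
| Friday's | 30.0 | 0.2 | 0 |
| Friday's | 50.0 | 0.3 | 0 |
| Friday's | 60.0 | 0 | 1.0 |
| Friday's | 80.0 | 0 | 0.6 |

(readings scatter by 1 percentage point)

- the earlier runs were read with a standard deviation of 1 percentage point
- "hardly changes" means that all values lie within two and a half points (for a concentration: within two and a half percent of the largest)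

1. amount of double product at the end, in percent of the substrate charged for noon, dusk, winter, spring, dawn, in this order
2. the course of these numbers from the first flask to the last (falls, then rises / hardly changes / rises all the way / falls all the way / rises, then falls)

1. In Wednesday's run substrate falls to 83.4% in 6.00 min with 16 mM of reagent. I take the rate as proportional to reagent, so with noon's charge held constant the substrate's half-life is about 14.7 min. That is far shorter than the 2.0 h allowed, so I expect noon's flask to stop for want of reagent, not of time.

2. At Wednesday's charge that half-life is 22.9 min, yet substrate still stands at 62.2% after 80.0 min, which is 3.49 half-lives. So I assume Wednesday's 16 mM of reagent has gone, and I define the cost, the reagent used per substrate lost: 1.57. Of the substrate lost that day, a share of 0.310 stands as double product.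

3. At that cost, noon's 25.0 mM of reagent removes 15.9 mM of substrate. That leaves 41.1% and gives 18.3% double product, the number I can commit to.

4. The weak link is the constant cost. Dusk's 50.0 mM would remove 31.8 mM, more than the 27 mM charged, so dusk's cost is at least 1.85. I take noon's cost midway, at 1.71. Noon then leaves 45.9% substrate and gives 16.8% double product.

5. My reckoning stops at noon. The forecast goes through the row, with 18.5%, 21%, 0.5%, 0%, 0%, a course that rises, then falls, and it starts from the same reading: “Wednesday stalls because the reagent runs out”.

    substrate + reagent → first product + by-product (k = 0.0402 M⁻¹ s⁻¹)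
    reagent + first product → double product + by-product (k = 0.0873 M⁻¹ s⁻¹)
    reagent + double product → triple product + by-product (k = 0.0815 M⁻¹ s⁻¹)
    reagent + triple product → tetra adduct + by-product (k = 0.0192 M⁻¹ s⁻¹)
    reagent + double product → over-reaction product (k = 0.00156 M⁻¹ s⁻¹)

The flasks give 16.5%, 19.7%, 1.79%, 0%, 0%, a course that rises, then falls, and the forecast holds within its margin. Noon's flask ends with substrate at 48.3% and reagent, the limiting reagent, at 0%, and a run ten times as long changes nothing. Noon's cost comes to 1.79, above my 1.71. Dusk's cost, reckoned the same way, comes to 2.42.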